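(The data were computed for substances that don't exist; noise was put on by code.)

In the first hours of the oak run G stays near the scatter: 1% at 1.50 h, 3% at 5.00 h. Then it climbs to 23% at 20.0 h.

| flask | E | Z | Q | remark | time |
|---|---|---|---|---|---|
| oak | 0.022 M | 10 mM | 1.2 mM | run made earlier |  |
| Sunday's | 0.060 M | 5.00 mM | 5.0 mM |  | 2.5 d |
| Saturday's | 0.0050 M | 5.00 mM | 1.2 mM |  | 2.5 d |
| Monday's | 0.080 M | 30.0 mM | 0.60 mM |  | 2.5 d |
| Thursday's | 0.020 M | 10.0 mM | 1.2 mM |  | 2.5 d |
| Wednesday's | 0.0050 M | 40.0 mM | 2.5 mM |  | 2.5 d |

oak run (percent of the E charged)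

| time / h | G / % |
|---|---|
| 1.50 | 1 |
| 3.00 | 1 |
| 5.00 | 3 |
| 8.00 | 11 |
| 12.0 | 13 |
| 20.0 | 23 |

(scatter of a reading: 2 percentage points)

- the earlier runs were read with a standard deviation of 2 percentage points
- on the list of suspects stand: E + Q <-> D; D -> Q + G; Z + Q <-> J; J -> Q + L; Q + G -> X
- no earlier run changes the charge of Q; that part of a forecast is a guess

* all flasks from highest to lowest amount of G, in percent of the E charged, at 2.5 d (Sunday's / Saturday's / Monday's / Thursday's / Wednesday's)
* the amount of G, in percent of the E charged of the flask you put first, at 2.5 d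
* the amount of G, in percent of the E charged of the flask you put last, at 2.5 d

Two views of these flasks are in dispute. The first counts speed: more Q turns E over faster, so the flask with the most Q should lead. The forecast takes this side. Of Sunday's it says “much Q and little Z, so nearly complete”. Its order is Sunday's > Saturday's > Wednesday's > Thursday's > Monday's, with 90% on top (range 68% to 100%) and 12% at the bottom (range 6% to 26%).

I count Q instead, and this reckoning is my own. Write the balance of Q. It cycles through D and J, but the suspect Q + G -> X removes it for good, and each Q lost takes one G with it. So a flask should be judged by the demand N, the turnovers each charged Q must deliver to finish the E, N = c_E/c_Q. That is the turnover number the recipe asks for.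

For Wednesday's N is 2.00. For Saturday's it is 4.17, for Sunday's 12.0, for Thursday's 16.7 and for Monday's 133. The oak run shows, as a reading, 4.22 turnovers by 20.0 h. So I rank the flasks by rising N, Wednesday's first, which differs from the forecast.

The same balance gives a ceiling. Once all Q in Wednesday's is X, G can stand at 50.0% of the E charged at most. I put Wednesday's near that figure. No earlier run changes Q, so my view is a guess too.

The simulation gives Wednesday's > Saturday's > Sunday's > Thursday's > Monday's, with 60.5% on top and 12.8% at the bottom.

    E + Q ⇌ D (K = 76.0 M⁻¹, k = 0.0150 M⁻¹ s⁻¹)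
    D → Q + G (k = 1.50 × 10⁻⁴ s⁻¹)
    Z + Q ⇌ J (K = 78.0 M⁻¹, k = 0.0190 M⁻¹ s⁻¹)
    J → Q + L (k = 2.50 × 10⁻⁴ s⁻¹)
    Q + G → X (k = 0.00180 M⁻¹ s⁻¹)

Wednesday's, with the smallest N, holds the most G. Its 60.5% stands above my ceiling, with 43.3% of its Q as X at 2.50 d. At 2.50 d Sunday's holds 6.31 G per charged Q against its N of 12.0, with 98.4% of its Q as X. The speed view holds earlier on: at 20.0 h, changing only Q from the oak charge to Wednesday's lifts G from 20.6% to 36.9%. Wednesday's read at 10 d keeps N at 2.00 and the ceiling at 50.0%. There 97.1% of Q is X, 3.17% of E remains, and G has fallen to 48.3%, under the ceiling.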